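**Retrosynthetic overview**

1. The target is reached by global desilylation, after a Heck coupling of 5-bromo-dihydrobenzofuran 10 with aryl vinyl ketone 12 builds the chalcone C=C.
2. Ketone 10 comes from an oxidative ring contraction of the (S)-2,4-diaryl-2H-chromene 8: the six-membered pyran ring (O1, C2, C3, C4, C4a, C8a) loses C4 from the ring and becomes the five-membered dihydrofuran ring, C4 ending up as the exocyclic aroyl C=O.
3. Enabling feature: C3 of the dihydrofuran carries both the fused benzene carbon C3a and the carbonyl carbon of the 2,4-dihydroxybenzoyl group (an α-aryl ketone). Putting that carbonyl carbon back between C3 and C3a gives a 4-aryl-pyran ring, and O1, ortho to C3a, makes C3a a strongly migrating aryl carbon.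
4. Chromene 8 comes from (S)-flavanone 3 by aryl-Grignard addition and dehydration; 3 comes from 6-bromochromone 1 by catalytic asymmetric conjugate arylation, which sets C2, the only centre set by a catalyst.
5. Ring order: the benzopyranone is bought, the pyran is carried to step 5, then contracted. Both resorcinol rings come from one batch of arylmagnesium reagent 6, made once in step 3 and used in steps 4 and 6.

Key step: step 5

Assumption: by analogy with the sense of addition to cyclic enones, (R)-t-BuPyOx should give the 2S flavanone; if the sense proves opposite, the (S)-ligand is used.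
Abbreviation: TBS = tert-butyldimethylsilyl; TBSO = tert-butyldimethylsilyloxy.

**Route**

Step 1
Reactants: 1 6-bromochromone (6-bromo-4H-chromen-4-one); 2 4-(TBSO)phenylboronic acid
Product: 3 (S)-6-bromo-2-[4-(TBSO)phenyl]chroman-4-one
Conditions: Pd(OCOCF3)2 (5 mol %), (R)-t-BuPyOx (6 mol %), NH4PF6 (30 mol %), H2O (5 equiv), ClCH2CH2Cl, 60 °C
Reagents that add atoms: none
Why: Asymmetric conjugate addition of an arylboronic acid to a chromone under cationic divalent-palladium/pyridine–oxazoline catalysis is an established flavanone synthesis; enantioface-selective insertion of C2=C3 into the aryl–palladium bond, steered by the tert-butyl group of the ligand, sets C2 as S, and because the cycle never passes through zerovalent palladium the C–Br bond should stay intact.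

Step 2
Reactants: 4 4-bromoresorcinol (4-bromobenzene-1,3-diol)
Product: 5 1-bromo-2,4-bis(TBSO)benzene
Conditions: TBSCl (2.4 equiv), imidazole (5 equiv), DMF, 25 °C
Reagents that add atoms: tert-butyldimethylsilyl chloride, CC(C)(C)[Si](C)(C)Cl
Why: Standard imidazole-promoted silylation of both phenols; the bulky silyl ethers should survive acid and trivalent iodine later and fall to fluoride at the end.

Step 3
Reactants: 5 1-bromo-2,4-bis(TBSO)benzene
Product: 6 [2,4-bis(TBSO)phenyl]magnesium bromide (one batch, kept as a titrated THF solution under argon at 0 °C)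
Conditions: Mg turnings (1.5 equiv, activated with BrCH2CH2Br), LiCl (1.2 equiv), THF, 25 °C; decanted from excess Mg and titrated against iodine
Reagents that add atoms: magnesium, [Mg]
Why: Grignard reagent formation by LiCl-assisted direct insertion of magnesium into the aryl C–Br bond should proceed at room temperature, where oxygen-to-carbon silyl migration of the ortho silyloxy group is slow, and the single batch is sized to supply both step 4 and step 6.

Step 4
Reactants: 6 [2,4-bis(TBSO)phenyl]magnesium bromide; 3 (S)-6-bromo-2-[4-(TBSO)phenyl]chroman-4-one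
Product: 8 (S)-6-bromo-4-[2,4-bis(TBSO)phenyl]-2-[4-(TBSO)phenyl]-2H-chromene, via flavan-4-ol 7 (not isolated)
Conditions: 6 (1.3 equiv), LaCl3·2LiCl (30 mol %), THF, −20 to 0 °C; H2O quench; then crude 7, PPTS (5 mol %), 4 Å MS, toluene, 25 °C, dark
Reagents that add atoms: none
Why: Grignard 1,2-addition to the flavanone carbonyl (LaCl3·2LiCl should favour addition over enolisation, which would open the pyranone by E1cB and erode the ee), followed by mild E1 dehydration of the doubly benzylic tertiary alcohol, whose only β-hydrogens sit on C3, should give the C3=C4 alkene; C2 is untouched, the C4 centre of 7 is destroyed, and exclusion of light guards C2 against electrocyclic opening of the chromene.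

Step 5
Reactants: 8 (S)-6-bromo-4-[2,4-bis(TBSO)phenyl]-2-[4-(TBSO)phenyl]-2H-chromene
Product: 10 (2S,3S)-5-bromo-3-[2,4-bis(TBSO)benzoyl]-2-[4-(TBSO)phenyl]-2,3-dihydro-1-benzofuran, via iodonium carbinol 9 (not isolated)
Conditions: 8 added to PhI(OH)OTs (1.1 equiv), MeCN/H2O (20:1), 0 °C, dark; then aq. NaHCO3
Reagents that add atoms: water, O (the ketone oxygen); hydroxy(tosyloxy)iodobenzene, OI(c1ccccc1)OS(=O)(=O)c1ccc(C)cc1 (its atoms stay only in intermediate 9)
Why: Proposed new method: the electron-rich C3=C4 bond of 8 should attack the trivalent iodine centre through C3 on the face anti to the C2 aryl group, water captures the doubly benzylic C4 cation to give 9, and in the conformer with the C2 aryl and C3 iodanyl groups both equatorial the C4–C4a bond lies antiperiplanar to C3–I, so C4a migrates from C4 to C3 with loss of PhI while the C4 hydroxyl collapses to the aryl ketone (a semipinacol-type 1,2-aryl shift through a phenonium-like bridge). The closest known reactions are the PhI(OH)OTs-mediated ring contraction of 1,2-dihydronaphthalenes to trans-1,3-disubstituted indanes and the trivalent-iodine ring contraction of flavanones to trans-2-aryl-2,3-dihydrobenzofuran-3-carboxylates; a 4-aryl-2H-chromene is a new substrate class and would deliver the ketone oxidation level directly. The five-membered O1–C2–C3–C3a–C7a ring is not closed by a cyclisation: it arises from the pyran ring by excision of C4, the new C3–C3a bond forming by 3-exo-type ipso attack of the arene on C3 and the old C4–C4a bond breaking. The new stereocentre C3 is controlled by C2: anti delivery of iodine and inversion at C3 during the shift place the aroyl group trans to the C2 aryl group (2S,3S), and any cis isomer should converge to trans by enolisation because C2 is untouched. The step needs migration of ring carbon C4a and not of the exocyclic resorcinyl ring, the C2 aryl group (isoflavone-type 2,3-shift), O1 or hydride; this is secured by the equatorial anchoring of the C2 aryl group (only the ring bonds are anti to C3–I, whichever face water takes at C4, and epoxide closure is geometrically excluded), by the C4 hydroxyl that pushes only a C4-to-C3 shift, and by O1 ortho to C4a that raises its migratory aptitude. Chemoselectivity for the alkene over the silyloxyarenes should follow from its much higher nucleophilicity and the bulk of the silyl groups.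

Step 6
Reactants: 6 [2,4-bis(TBSO)phenyl]magnesium bromide; 11 N-methoxy-N-methylacrylamide
Product: 12 1-[2,4-bis(TBSO)phenyl]prop-2-en-1-one
Conditions: 6 (1.1 equiv), THF, −78 to −20 °C; inverse quench into cold 1 M aq. HCl; used at once (BHT trace)
Reagents that add atoms: none
Why: Ketone synthesis from an N-methoxy-N-methylamide: the chelated tetrahedral magnesium adduct persists until the quench, so no second addition occurs, and the cold acidic inverse quench protonates the liberated amine before it can add to the new enone.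

Step 7
Reactants: 10 (2S,3S)-5-bromo-3-[2,4-bis(TBSO)benzoyl]-2-[4-(TBSO)phenyl]-2,3-dihydro-1-benzofuran; 12 1-[2,4-bis(TBSO)phenyl]prop-2-en-1-one
Product: 13 (E)-3-{(2S,3S)-3-[2,4-bis(TBSO)benzoyl]-2-[4-(TBSO)phenyl]-2,3-dihydro-1-benzofuran-5-yl}-1-[2,4-bis(TBSO)phenyl]prop-2-en-1-one
Conditions: Pd(P(t-Bu)3)2 (5 mol %), Cy2NMe (1.3 equiv), 12 (1.5 equiv), dioxane, 25 to 40 °C
Reagents that add atoms: none
Why: Heck reaction: oxidative addition of the aryl bromide to the zerovalent palladium/P(t-Bu)3 catalyst near room temperature, syn carbopalladation at the unsubstituted terminus of the enone and syn β-hydride elimination should give the E alkene only, while the hindered amine and low temperature should leave the enolisable C3–H (hence the trans relationship and the ee) untouched.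

Step 8
Reactants: 13 pentakis-TBS ether of the target
Product: 14 (E)-3-[(2S,3S)-3-(2,4-dihydroxybenzoyl)-2-(4-hydroxyphenyl)-2,3-dihydro-1-benzofuran-5-yl]-1-(2,4-dihydroxyphenyl)prop-2-en-1-one (target)
Conditions: TBAF (6 equiv), AcOH (6 equiv), THF, 0 to 25 °C
Reagents that add atoms: none
Why: Fluoride cleavage of the five aryl silyl ethers; buffering with AcOH keeps the phenols protonated, which should prevent E1cB opening of the dihydrofuran, epimerisation at C3 and cyclisation of the 2'-hydroxychalcone to a flavanone.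

**Compound list**

1 | 6-bromochromone (6-bromo-4H-chromen-4-one) | O=c1ccoc2ccc(Br)cc12 | starting material
2 | 4-(TBSO)phenylboronic acid | OB(O)c1ccc(O[Si](C)(C)C(C)(C)C)cc1 | starting material
3 | (S)-6-bromo-2-[4-(TBSO)phenyl]chroman-4-one | O=C1C[C@@H](c2ccc(O[Si](C)(C)C(C)(C)C)cc2)Oc2ccc(Br)cc21 | intermediate
4 | 4-bromoresorcinol (4-bromobenzene-1,3-diol) | Oc1ccc(Br)c(O)c1 | starting material
5 | 1-bromo-2,4-bis(TBSO)benzene | Brc1ccc(O[Si](C)(C)C(C)(C)C)cc1O[Si](C)(C)C(C)(C)C | intermediate
6 | [2,4-bis(TBSO)phenyl]magnesium bromide | Br[Mg]c1ccc(O[Si](C)(C)C(C)(C)C)cc1O[Si](C)(C)C(C)(C)C | intermediate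
7 | (2S)-6-bromo-4-[2,4-bis(TBSO)phenyl]-2-[4-(TBSO)phenyl]chroman-4-ol, both C4 epimers (C4 left undefined) | OC1(c2ccc(O[Si](C)(C)C(C)(C)C)cc2O[Si](C)(C)C(C)(C)C)C[C@@H](c2ccc(O[Si](C)(C)C(C)(C)C)cc2)Oc2ccc(Br)cc21 | intermediate
8 | (S)-6-bromo-4-[2,4-bis(TBSO)phenyl]-2-[4-(TBSO)phenyl]-2H-chromene | Brc1ccc2c(c1)C(c1ccc(O[Si](C)(C)C(C)(C)C)cc1O[Si](C)(C)C(C)(C)C)=C[C@@H](c1ccc(O[Si](C)(C)C(C)(C)C)cc1)O2 | intermediate
9 | (2R,3R,4S)-{6-bromo-4-[2,4-bis(TBSO)phenyl]-4-hydroxy-2-[4-(TBSO)phenyl]chroman-3-yl}(phenyl)iodonium tosylate; iodine at C3 anti to the C2 aryl group, hydroxyl at C4 drawn anti to iodine (the C4 epimer would react alike) | Brc1ccc2c(c1)[C@](O)(c1ccc(O[Si](C)(C)C(C)(C)C)cc1O[Si](C)(C)C(C)(C)C)[C@H]([I+]c1ccccc1)[C@@H](c1ccc(O[Si](C)(C)C(C)(C)C)cc1)O2.Cc1ccc(S(=O)(=O)[O-])cc1 | intermediate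
10 | (2S,3S)-5-bromo-3-[2,4-bis(TBSO)benzoyl]-2-[4-(TBSO)phenyl]-2,3-dihydro-1-benzofuran (trans) | Brc1ccc2c(c1)[C@H](C(=O)c1ccc(O[Si](C)(C)C(C)(C)C)cc1O[Si](C)(C)C(C)(C)C)[C@@H](c1ccc(O[Si](C)(C)C(C)(C)C)cc1)O2 | intermediate
11 | N-methoxy-N-methylacrylamide | C=CC(=O)N(C)OC | starting material
12 | 1-[2,4-bis(TBSO)phenyl]prop-2-en-1-one | C=CC(=O)c1ccc(O[Si](C)(C)C(C)(C)C)cc1O[Si](C)(C)C(C)(C)C | intermediate
13 | (E)-3-{(2S,3S)-3-[2,4-bis(TBSO)benzoyl]-2-[4-(TBSO)phenyl]-2,3-dihydro-1-benzofuran-5-yl}-1-[2,4-bis(TBSO)phenyl]prop-2-en-1-one | O=C(/C=C/c1ccc2c(c1)[C@H](C(=O)c1ccc(O[Si](C)(C)C(C)(C)C)cc1O[Si](C)(C)C(C)(C)C)[C@@H](c1ccc(O[Si](C)(C)C(C)(C)C)cc1)O2)c1ccc(O[Si](C)(C)C(C)(C)C)cc1O[Si](C)(C)C(C)(C)C | intermediate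
14 | (E)-3-[(2S,3S)-3-(2,4-dihydroxybenzoyl)-2-(4-hydroxyphenyl)-2,3-dihydro-1-benzofuran-5-yl]-1-(2,4-dihydroxyphenyl)prop-2-en-1-one | O=C(/C=C/c1ccc2c(c1)[C@H](C(=O)c1ccc(O)cc1O)[C@@H](c1ccc(O)cc1)O2)c1ccc(O)cc1O | target

**Step count and risks**

Total steps: 8. Longest linear sequence: 6 (steps 2, 3, 4, 5, 7, 8).

Steps most likely to fail:

1. Step 5 (proposed new method). What may go wrong: migration of the wrong group (exocyclic resorcinyl ring or C2 aryl group instead of C4a), oxidation of the chromene to a flavylium ion by hydride loss, acid-induced disproportionation of the chromene by the liberated sulfonic acid, or attack of the iodane on the silyloxyarenes. Fallback with known chemistry, setting out from 3 and coming back at 10: the established trivalent-iodine ring contraction of flavanones (PhI(OAc)2, H2SO4, HC(OMe)3, 25 to 50 °C; 1,2-shift of C4a in the 3-iodanyl dimethyl ketal) should give methyl (2S,3S)-5-bromo-2-[4-(TBSO)phenyl]-2,3-dihydro-1-benzofuran-3-carboxylate F1. Non-basic aminolysis (Me(MeO)NH·HCl, AlMe3, CH2Cl2, 0 to 25 °C) should convert it into (2S,3S)-5-bromo-N-methoxy-N-methyl-2-[4-(TBSO)phenyl]-2,3-dihydro-1-benzofuran-3-carboxamide F2. Addition of arylmagnesium bromide 6 (from the step 3 batch; THF, −40 °C) should then give ketone 10.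

2. Step 4. What may go wrong: enolisation of the flavanone by the hindered ortho-substituted arylmagnesium reagent with E1cB ring opening (loss of material and of ee), or acid-mediated disproportionation of the chromene during dehydration. Fallback, setting out from 3 and 5 and coming back at 8: the polarity is reversed to a cross-coupling. Ketone 3 is converted without enolate formation (Tf2O, 2,6-di-tert-butyl-4-methylpyridine, CH2Cl2, 0 to 25 °C) into (S)-6-bromo-2-[4-(TBSO)phenyl]-2H-chromen-4-yl trifluoromethanesulfonate F3. Bromide 5 is borylated (B2pin2, PdCl2(dppf), KOAc, dioxane, 80 °C) to 2-[2,4-bis(TBSO)phenyl]-4,4,5,5-tetramethyl-1,3,2-dioxaborolane F4. Suzuki–Miyaura coupling of F3 with F4 (Pd(PPh3)4, K3PO4, THF/H2O, 40 °C), in which the alkenyl triflate should undergo oxidative addition before the aryl bromide, gives chromene 8.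

3. Step 7. What may go wrong: polymerisation of the vinyl ketone, amine-mediated enolisation at C3 with E1cB opening and reclosure of the dihydrofuran (erosion of ee), or sluggish oxidative addition of the electron-rich aryl bromide. Fallback, setting out from 10 and coming back at 13: a base-free two-step installation of the enone. Stille coupling of 10 with tributyl(vinyl)stannane (Pd(PPh3)4, toluene, 80 °C) should give (2S,3S)-3-[2,4-bis(TBSO)benzoyl]-2-[4-(TBSO)phenyl]-5-vinyl-2,3-dihydro-1-benzofuran F5. Olefin cross-metathesis of F5 with vinyl ketone 12 (second-generation Hoveyda–Grubbs catalyst, RuCl2(H2IMes)(=CH-2-(i-PrO)C6H4), 5 mol %, CH2Cl2, 40 °C) should give the E enone 13.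

Further compounds
F1 | step 5 | methyl (2S,3S)-5-bromo-2-[4-(TBSO)phenyl]-2,3-dihydro-1-benzofuran-3-carboxylate | Brc1ccc2c(c1)[C@H](C(=O)OC)[C@@H](c1ccc(O[Si](C)(C)C(C)(C)C)cc1)O2
F2 | step 5 | (2S,3S)-5-bromo-N-methoxy-N-methyl-2-[4-(TBSO)phenyl]-2,3-dihydro-1-benzofuran-3-carboxamide | Brc1ccc2c(c1)[C@H](C(=O)N(C)OC)[C@@H](c1ccc(O[Si](C)(C)C(C)(C)C)cc1)O2
F3 | step 4 | (S)-6-bromo-2-[4-(TBSO)phenyl]-2H-chromen-4-yl trifluoromethanesulfonate | Brc1ccc2c(c1)C(OS(=O)(=O)C(F)(F)F)=C[C@@H](c1ccc(O[Si](C)(C)C(C)(C)C)cc1)O2
F4 | step 4 | 2-[2,4-bis(TBSO)phenyl]-4,4,5,5-tetramethyl-1,3,2-dioxaborolane | CC1(C)OB(c2ccc(O[Si](C)(C)C(C)(C)C)cc2O[Si](C)(C)C(C)(C)C)OC1(C)C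
F5 | step 7 | (2S,3S)-3-[2,4-bis(TBSO)benzoyl]-2-[4-(TBSO)phenyl]-5-vinyl-2,3-dihydro-1-benzofuran | C=Cc1ccc2c(c1)[C@H](C(=O)c1ccc(O[Si](C)(C)C(C)(C)C)cc1O[Si](C)(C)C(C)(C)C)[C@@H](c1ccc(O[Si](C)(C)C(C)(C)C)cc1)O2
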